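**Retrosynthetic overview**

1. Feature: in each coumarin the benzene ring carries oxygen at C8a, the side-chain CH2 at C8, OMe at C7, hydrogen at C6 and C5 and carbon at C4a. This is the pattern a vinylketene and a 1-methoxyalkyne give on benzannulation, with the alkyne substituent between the two oxygens.
2. Lactone rings last: O1–C2 and C3=C4 of both pyranones from a bis-salicylaldehyde and Ph3P=C=C=O; the aldehydes come from salicylate esters.
3. Benzene rings: both are built in one operation from an acyclic (S,S)-bis(methoxyalkyne) silyl ether and two molecules of methyl (E)-5-diazo-4-oxopent-2-enoate (C8–C8a, C6–C7 and C4a–C8a in each ring).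
4. Bis-alkyne: two acetylide displacements on a bis-triflate; the tertiary–secondary ether by opening an (S)-prenol epoxide at its tertiary carbon with the isopropenyl carbinol made from the same epoxide, so one asymmetric epoxidation supplies both stereocentres.
5. Ring order: the two benzene rings together, then the two pyranone rings together.

Key step: step 11

Remark: both stereocentres of the target are S. "A side" means the isopropenyl-bearing half and "B side" the gem-dimethyl carbinol half. The A-side carbinol carbon keeps one spatial arrangement throughout but is labelled R while it carries CH2O instead of CH2C. The diazo ketone is made by diazo transfer to the purchased methyl ketone, because diazomethane would add as a 1,3-dipole to the fumarate-type double bond of an acid chloride. In the twofold steps 9 and 11 two molecules of the numbered partner are consumed, one per arm; the second molecule is entered under the reagents that add atoms.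

**Route**

Step 1
Reactants: 1 3-methylbut-2-en-1-ol (prenol)
Product: 2 (S)-(3,3-dimethyloxiran-2-yl)methanol
Conditions: Ti(OiPr)4 (cat.), L-(+)-diisopropyl tartrate (cat.), t-BuOOH, 4 Å molecular sieves, CH2Cl2, −20 °C; non-aqueous work-up
Reagents that add atoms: tert-butyl hydroperoxide, CC(C)(C)OO
Why: Sharpless asymmetric epoxidation of an allylic alcohol, in which the L-(+)-tartrate ligand directs oxygen to the face that gives the (S)-epoxide; this single centre later becomes both stereocentres of the target.

Step 2
Reactants: 2 (S)-(3,3-dimethyloxiran-2-yl)methanol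
Product: 3 (S)-3-{[(4-methoxybenzyl)oxy]methyl}-2,2-dimethyloxirane
Conditions: NaH, 4-methoxybenzyl chloride, Bu4NI (cat.), THF/DMF, 0 °C → rt
Reagents that add atoms: 4-methoxybenzyl chloride, COc1ccc(CCl)cc1
Why: Williamson etherification of the primary alkoxide under aprotic conditions, where Payne rearrangement of the trisubstituted epoxide is not favoured; the PMB ether tolerates the catalytic Lewis acid of step 4 and is later removed oxidatively beside a silyl ether.

Step 3
Reactants: 3 (S)-3-{[(4-methoxybenzyl)oxy]methyl}-2,2-dimethyloxirane (part of the material)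
Product: 4 (2R)-1-[(4-methoxybenzyl)oxy]-3-methylbut-3-en-2-ol
Conditions: diethylaluminium 2,2,6,6-tetramethylpiperidide (from Et2AlCl and lithium 2,2,6,6-tetramethylpiperidide), toluene, 0 °C; aq. potassium sodium tartrate work-up
Reagents that add atoms: none
Why: Aluminium amide-mediated isomerisation of a trisubstituted epoxide to an allylic alcohol, in which aluminium binds the epoxide oxygen and the amide removes a methyl proton in a cyclic syn elimination that breaks the tertiary C–O bond, so the carbinol carbon keeps its configuration and is called R only because CH2O now outranks the isopropenyl carbon.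

Step 4
Reactants: 3 (S)-3-{[(4-methoxybenzyl)oxy]methyl}-2,2-dimethyloxirane; 4 (2R)-1-[(4-methoxybenzyl)oxy]-3-methylbut-3-en-2-ol
Product: 5 (2S)-1-[(4-methoxybenzyl)oxy]-3-({(2R)-1-[(4-methoxybenzyl)oxy]-3-methylbut-3-en-2-yl}oxy)-3-methylbutan-2-ol
Conditions: 4 (3 equiv), BF3·OEt2 (0.1 equiv), CH2Cl2, −30 → 0 °C, slow addition of 3; Et3N quench; excess 4 recovered
Reagents that add atoms: none
Why: Lewis-acid-catalysed alcoholysis of a trisubstituted epoxide, which opens at the tertiary carbon that best carries positive charge (the CH2OPMB group disfavours the secondary carbon further); neither the epoxide CH–O bond nor the C–O bond of the carbinol is broken, so both centres are carried over, and the diastereomer from the minor enantiomers should be removable by chromatography.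

Step 5
Reactants: 5 coupled secondary alcohol
Product: 6 tert-butyldimethylsilyl ether of 5
Conditions: TBSOTf, 2,6-lutidine, CH2Cl2, −78 → 0 °C
Reagents that add atoms: tert-butyldimethylsilyl trifluoromethanesulfonate, CC(C)(C)[Si](C)(C)OS(=O)(=O)C(F)(F)F
Why: Silylation of a hindered secondary alcohol with a silyl triflate, which masks the hydroxyl against the triflation, the acetylide, the ketene and the phosphorus ylide of the later steps.

Step 6
Reactants: 6 bis-PMB silyl ether
Product: 7 (2R)-2-{[(3S)-3-[(tert-butyldimethylsilyl)oxy]-4-hydroxy-2-methylbutan-2-yl]oxy}-3-methylbut-3-en-1-ol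
Conditions: DDQ (2.4 equiv), CH2Cl2/pH 7 buffer, 0 °C → rt
Reagents that add atoms: none
Why: Oxidative PMB ether cleavage by hydride abstraction and hydrolysis of the oxocarbenium ion, to which the silyl ether, the tertiary ether and the 1,1-disubstituted alkene are inert.

Step 7
Reactants: 7 diol
Product: 8 bis(trifluoromethanesulfonate) of diol 7
Conditions: Tf2O (2.4 equiv), 2,6-lutidine, CH2Cl2, −78 °C; cold work-up, used at once
Reagents that add atoms: trifluoromethanesulfonic anhydride, O=S(=O)(OS(=O)(=O)C(F)(F)F)C(F)(F)F
Why: O-sulfonylation of the two primary alcohols gives the bis-triflate, the leaving group reactive enough for acetylide displacement at low temperature at carbons β to oxygen.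

Step 8
Reactants: 9 2-chloro-1,1-dimethoxyethane (chloroacetaldehyde dimethyl acetal)
Product: 11 methoxyethyne, via sodium methoxyacetylide 10 (not isolated)
Conditions: NaNH2 (3 equiv), liquid NH3, −33 °C; then saturated aq. NaCl, −20 °C; distillation into a cold trap
Reagents that add atoms: none
Why: Twofold base-induced elimination (loss of methanol, then of HCl) from the chloroacetal gives sodium methoxyacetylide, which is protonated on quenching; distilling the free alkyne keeps amine and methoxide by-products away from the triflate of step 9.

Step 9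
Reactants: 8 bis-triflate; 11 methoxyethyne (two molecules react, one per triflate)
Product: 13 (S,S)-bis(methoxyalkyne) TBS ether, via lithium methoxyacetylide 12 (not isolated)
Conditions: 11 (5 equiv), n-BuLi (4.5 equiv), THF, −78 °C; then 8, DMPU, −78 → −20 °C; base-washed silica
Reagents that add atoms: second molecule of methoxyethyne 11, C#COC
Why: SN2 alkylation of lithium methoxyacetylide by each of the two primary triflates, one acetylide per triflate, which forms both CH2–C≡C bonds without touching the adjacent stereocentres (the A-side label changes from R to S by CIP priority only).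

Step 10
Reactants: 14 methyl (E)-4-oxopent-2-enoate
Product: 16 methyl (E)-5-diazo-4-oxopent-2-enoate, via trifluoroacetyl diketone 15 (not isolated)
Conditions: LiN(SiMe3)2, THF, −78 °C (14 added to the base); CF3CO2CH2CF3, −78 °C; 5% aq. HCl wash; crude 15, then MsN3, Et3N, H2O (1 equiv), MeCN, rt
Reagents that add atoms: methanesulfonyl azide, CS(=O)(=O)N=[N+]=[N-]
Why: Regitz-type diazo transfer in its detrifluoroacetylative form, in which the kinetic enolate of the methyl ketone is trifluoroacetylated and the activated 1,3-dicarbonyl takes the diazo group from the sulfonyl azide with loss of the trifluoroacetyl group, under conditions mild enough for an enone.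

Step 11
Reactants: 13 (S,S)-bis(methoxyalkyne) TBS ether; 16 methyl (E)-5-diazo-4-oxopent-2-enoate (two molecules are taken up, one per alkyne)
Product: 20 (S,S)-bis(methyl salicylate) TBS ether, via vinylketene 17 (not isolated), via bis(vinylcyclobutenone) 18 (not isolated), via bis(dienylketene) 19 (not isolated)
Conditions: 16 (4 equiv, in portions), ClCH2CH2Cl, hν 254 nm (low-pressure Hg lamps, quartz), rt; then 80 °C
Reagents that add atoms: second molecule of methyl (E)-5-diazo-4-oxopent-2-enoate 16, COC(=O)/C=C/C(=O)C=[N+]=[N-]
Why: Light expels N2 from each molecule of 16 and Wolff rearrangement gives vinylketene 17; one molecule of 17 adds through its ketene C=C to each of the two ynol ethers in a [2+2] cycloaddition in which the nucleophilic chain-bearing alkyne carbon bonds to the ketene carbonyl carbon (C8–C8a) and the methoxy-bearing carbon to the ketene α-carbon (C7–C6), giving 4-vinylcyclobutenone 18, which opens by 4π electrocyclic cleavage to dienylketene 19. Each benzene ring is then closed by a 6π electrocyclisation that joins the ketene carbon to the ester-bearing vinyl terminus (C4a–C8a), and tautomerisation gives the phenol with the ester ortho to it. The closest known reaction is the photochemical Wolff variant of the Danheiser benzannulation of α-diazo enones with alkoxyalkynes, which gives resorcinol monoethers of this substitution pattern; here the vinyl terminus carries an ester and the sequence runs twice on one molecule. No stereocentre is formed (the sp3 ring carbon of 18 is lost on aromatisation) and the two existing centres lie outside the reacting π systems. The step needs the [2+2] regiochemistry that places the chain carbon next to the phenol, which the polarisation of the ynol ether secures, and chemoselectivity for the alkynes over the 1,1-disubstituted alkene, which the much higher reactivity of an electron-rich alkyne toward ketenes secures; the excess of 16 is meant to drive both arms to completion. The intramolecular hydrogen bond and double ortho substitution of the product phenols should limit their acylation by surplus ketene.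

Step 12
Reactants: 20 (S,S)-bis(methyl salicylate) TBS ether
Product: 21 (S,S)-bis(2-hydroxybenzyl alcohol) TBS ether
Conditions: LiAlH4, THF, 0 °C; aq. potassium sodium tartrate work-up (neutral)
Reagents that add atoms: none
Why: Hydride reduction of both esters to benzylic alcohols (the phenoxides consume extra hydride), which would also cleave any aryl ester formed by O-acylation in step 11 and leaves the silyl ether, the ethers and the alkene untouched.

Step 13
Reactants: 21 (S,S)-bis(2-hydroxybenzyl alcohol) TBS ether
Product: 22 (S,S)-bis-salicylaldehyde TBS ether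
Conditions: MnO2 (activated, excess), CH2Cl2, rt
Reagents that add atoms: none
Why: Selective MnO2 oxidation of activated benzylic alcohols to the hydrogen-bonded salicylaldehydes, without effect on the silyl ether or the alkene.

Step 14
Reactants: 22 (S,S)-bis-salicylaldehyde TBS ether
Product: 24 (S,S)-bis-coumarin TBS ether, via bis(phosphoranylideneacetate) 23 (not isolated)
Conditions: Ph3P=C=C=O (2.5 equiv, one molecule per ring), toluene, 110 °C
Reagents that add atoms: (triphenylphosphoranylidene)ketene, O=C=C=P(c1ccccc1)(c1ccccc1)c1ccccc1
Why: Coumarin synthesis with the Bestmann ylide, in which each phenol adds to one molecule of the cumulated ylide to give an aryl (triphenylphosphoranylidene)acetate whose intramolecular Wittig reaction with the ortho aldehyde forms C3=C4 and closes the lactone ring, the ring enforcing the cis geometry.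

Step 15
Reactants: 24 (S,S)-bis-coumarin TBS ether
Product: 25 8-[(2S)-2-hydroxy-3-{[(2S)-1-(7-methoxy-2-oxo-2H-chromen-8-yl)-3-methylbut-3-en-2-yl]oxy}-3-methylbutyl]-7-methoxy-2H-chromen-2-one (target)
Conditions: HF·pyridine, pyridine, THF, 0 °C → rt
Reagents that add atoms: none
Why: Fluoride-mediated desilylation under buffered, non-basic conditions, which spares the lactones, the tertiary ether and both stereocentres.

**Compound list**

1 | 3-methylbut-2-en-1-ol (prenol) | CC(C)=CCO | starting material
2 | (S)-(3,3-dimethyloxiran-2-yl)methanol | CC1(C)O[C@H]1CO | intermediate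
3 | (S)-3-{[(4-methoxybenzyl)oxy]methyl}-2,2-dimethyloxirane | CC1(C)O[C@H]1COCc1ccc(OC)cc1 | intermediate
4 | (2R)-1-[(4-methoxybenzyl)oxy]-3-methylbut-3-en-2-ol | C=C(C)[C@@H](O)COCc1ccc(OC)cc1 | intermediate
5 | (2S)-1-[(4-methoxybenzyl)oxy]-3-({(2R)-1-[(4-methoxybenzyl)oxy]-3-methylbut-3-en-2-yl}oxy)-3-methylbutan-2-ol | C=C(C)[C@H](COCc1ccc(OC)cc1)OC(C)(C)[C@@H](O)COCc1ccc(OC)cc1 | intermediate
6 | tert-butyldimethylsilyl ether of 5 at the secondary hydroxyl (A side R, B side S) | C=C(C)[C@H](COCc1ccc(OC)cc1)OC(C)(C)[C@@H](O[Si](C)(C)C(C)(C)C)COCc1ccc(OC)cc1 | intermediate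
7 | (2R)-2-{[(3S)-3-[(tert-butyldimethylsilyl)oxy]-4-hydroxy-2-methylbutan-2-yl]oxy}-3-methylbut-3-en-1-ol | C=C(C)[C@H](CO)OC(C)(C)[C@@H](O[Si](C)(C)C(C)(C)C)CO | intermediate
8 | bis(trifluoromethanesulfonate) of diol 7 (A side R, B side S) | C=C(C)[C@H](COS(=O)(=O)C(F)(F)F)OC(C)(C)[C@@H](O[Si](C)(C)C(C)(C)C)COS(=O)(=O)C(F)(F)F | intermediate
9 | 2-chloro-1,1-dimethoxyethane (chloroacetaldehyde dimethyl acetal) | COC(CCl)OC | starting material
10 | sodium methoxyacetylide | [Na+].[C-]#COC | intermediate
11 | methoxyethyne | C#COC | intermediate
12 | lithium methoxyacetylide | [Li]C#COC | intermediate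
13 | tert-butyl{[(3S)-6-methoxy-2-{[(3S)-6-methoxy-2-methylhex-1-en-5-yn-3-yl]oxy}-2-methylhex-5-yn-3-yl]oxy}dimethylsilane | C=C(C)[C@H](CC#COC)OC(C)(C)[C@@H](O[Si](C)(C)C(C)(C)C)CC#COC | intermediate
14 | methyl (E)-4-oxopent-2-enoate | COC(=O)/C=C/C(C)=O | starting material
15 | methyl (E)-7,7,7-trifluoro-4,6-dioxohept-2-enoate | COC(=O)/C=C/C(=O)CC(=O)C(F)(F)F | intermediate
16 | methyl (E)-5-diazo-4-oxopent-2-enoate | COC(=O)/C=C/C(=O)C=[N+]=[N-] | intermediate
17 | methyl (2E)-5-oxopenta-2,4-dienoate (vinylketene) | COC(=O)/C=C/C=C=O | intermediate
18 | bis(vinylcyclobutenone): 13 in which each CH2–C≡C–OMe has become CH2 on C2 of a 3-methoxy-4-[(E)-2-(methoxycarbonyl)ethenyl]cyclobut-2-en-1-one (ring C4 of either configuration) | C=C(C)[C@H](CC1=C(OC)C(/C=C/C(=O)OC)C1=O)OC(C)(C)[C@@H](O[Si](C)(C)C(C)(C)C)CC1=C(OC)C(/C=C/C(=O)OC)C1=O | intermediate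
19 | bis(dienylketene): each arm CH2–C(=C=O)–C(OMe)=CH–CH=CH–CO2Me | C=C(C)[C@H](CC(=C=O)C(OC)=C/C=C/C(=O)OC)OC(C)(C)[C@@H](O[Si](C)(C)C(C)(C)C)CC(=C=O)C(OC)=C/C=C/C(=O)OC | intermediate
20 | (S,S)-bis(methyl salicylate): 13 in which each CH2–C≡C–OMe has become CH2–aryl, aryl = 2-hydroxy-6-methoxy-3-(methoxycarbonyl)phenyl | C=C(C)[C@H](Cc1c(OC)ccc(C(=O)OC)c1O)OC(C)(C)[C@@H](O[Si](C)(C)C(C)(C)C)Cc1c(OC)ccc(C(=O)OC)c1O | intermediate
21 | (S,S)-bis(2-hydroxybenzyl alcohol): aryl = 2-hydroxy-3-(hydroxymethyl)-6-methoxyphenyl | C=C(C)[C@H](Cc1c(OC)ccc(CO)c1O)OC(C)(C)[C@@H](O[Si](C)(C)C(C)(C)C)Cc1c(OC)ccc(CO)c1O | intermediate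
22 | (S,S)-bis-salicylaldehyde: aryl = 3-formyl-2-hydroxy-6-methoxyphenyl | C=C(C)[C@H](Cc1c(OC)ccc(C=O)c1O)OC(C)(C)[C@@H](O[Si](C)(C)C(C)(C)C)Cc1c(OC)ccc(C=O)c1O | intermediate
23 | bis[aryl (triphenylphosphoranylidene)acetate] of 22 (each phenol oxygen acylated by C(=O)CH=PPh3) | C=C(C)[C@H](Cc1c(OC)ccc(C=O)c1OC(=O)C=P(c2ccccc2)(c2ccccc2)c2ccccc2)OC(C)(C)[C@@H](O[Si](C)(C)C(C)(C)C)Cc1c(OC)ccc(C=O)c1OC(=O)C=P(c2ccccc2)(c2ccccc2)c2ccccc2 | intermediate
24 | (S,S)-bis-coumarin TBS ether: aryl = 7-methoxy-2-oxo-2H-chromen-8-yl | C=C(C)[C@H](Cc1c(OC)ccc2ccc(=O)oc12)OC(C)(C)[C@@H](O[Si](C)(C)C(C)(C)C)Cc1c(OC)ccc2ccc(=O)oc12 | intermediate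
25 | 8-[(2S)-2-hydroxy-3-{[(2S)-1-(7-methoxy-2-oxo-2H-chromen-8-yl)-3-methylbut-3-en-2-yl]oxy}-3-methylbutyl]-7-methoxy-2H-chromen-2-one | C=C(C)[C@H](Cc1c(OC)ccc2ccc(=O)oc12)OC(C)(C)[C@@H](O)Cc1c(OC)ccc2ccc(=O)oc12 | target

**Step count**

Total: 15 steps. Longest linear sequence: 13 steps (steps 1–7, 9, 11–15, from prenol).

**Steps most likely to fail**

Step 11. The twofold photochemical cascade may stall or be diverted: the acceptor-substituted diazo ketone may photoisomerise or add to itself, the salicylate product may absorb the light, only one arm may react, or surplus ketene may acylate the phenols. The fallback runs the same benzannulation thermally with the parent vinylketene and adds the C4a carbon afterwards. It sets out from 13, which would be heated in toluene at 80 °C with an excess of cyclobut-2-en-1-one F1 (prepared by dehydrobromination of 3-bromocyclobutanone with tributylamine), one molecule reacting at each alkyne. The same [2+2], 4π opening and 6π closure should give the bis(2-alkyl-3-methoxyphenol) F2. Magnesium-mediated ortho-formylation (MgCl2, Et3N, paraformaldehyde, MeCN, reflux) can occur only at the one free position ortho to each phenol, the future C4a, and should give bis-salicylaldehyde 22, where the route is rejoined without steps 12 and 13.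

Step 4. The Lewis acid may divert the activated epoxide by hydride shift to a ketone (Meinwald rearrangement), elimination or fluoride capture before the hindered secondary carbinol attacks the tertiary carbon; some PMB ether may also be lost. The fallback delivers the alkoxide from inside a metal chelate instead of from outside. It sets out from the free epoxy alcohol 2 and carbinol 4: Ti(OiPr)4 is exchanged with an excess of 4 (isopropanol removed), 2 is bound to the same titanium centre through its hydroxyl, and warming should transfer the alkoxide of 4 to C3 of the chelated epoxide, the tertiary carbon, giving the diol F3. Dibutylstannylene acetal formation (Bu2SnO, toluene, reflux) and alkylation with 4-methoxybenzyl chloride and Bu4NI at the primary oxygen then returns to 5.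

Step 9. Elimination or decomposition of the B-side triflate, which lies next to the silyloxy-bearing carbon and the quaternary centre, may outrun substitution, so that only the A-side alkyne is installed. The fallback attacks the B-side carbon as a terminal epoxide instead. It sets out from 5: DDQ in wet CH2Cl2 should remove both PMB groups to give the triol F4, and Tf2O with 2,6-lutidine at −78 °C should triflate only the two primary hydroxyls to give the hydroxy bis-triflate F5. Adding F5 to an excess of 12 in THF/DMPU at −78 °C should close the B-side hydroxy triflate to the terminal epoxide and displace the less hindered A-side triflate, giving the epoxy alkyne F6, which is isolated. BF3·OEt2-promoted opening of the epoxide at its CH2 by 12 (Yamaguchi alkynylation, THF, −78 °C) should then give the bis-alkyne alcohol F7, and silylation (TBSCl, imidazole, DMF) returns to 13.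

**Further compounds**

F1 | step 11 | cyclobut-2-en-1-one | O=C1C=CC1
F2 | step 11 | (S,S)-bis(2-alkyl-3-methoxyphenol): 13 in which each CH2–C≡C–OMe has become CH2–(2-hydroxy-6-methoxyphenyl) | C=C(C)[C@H](Cc1c(OC)cccc1O)OC(C)(C)[C@@H](O[Si](C)(C)C(C)(C)C)Cc1c(OC)cccc1O
F3 | step 4 | (2S)-3-({(2R)-1-[(4-methoxybenzyl)oxy]-3-methylbut-3-en-2-yl}oxy)-3-methylbutane-1,2-diol | C=C(C)[C@H](COCc1ccc(OC)cc1)OC(C)(C)[C@@H](O)CO
F4 | step 9 | (2S)-3-{[(2R)-1-hydroxy-3-methylbut-3-en-2-yl]oxy}-3-methylbutane-1,2-diol | C=C(C)[C@H](CO)OC(C)(C)[C@@H](O)CO
F5 | step 9 | bis(trifluoromethanesulfonate) of F4 at the two primary hydroxyls | C=C(C)[C@H](COS(=O)(=O)C(F)(F)F)OC(C)(C)[C@@H](O)COS(=O)(=O)C(F)(F)F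
F6 | step 9 | (2S)-2-(2-{[(3S)-6-methoxy-2-methylhex-1-en-5-yn-3-yl]oxy}propan-2-yl)oxirane | C=C(C)[C@H](CC#COC)OC(C)(C)[C@@H]1CO1
F7 | step 9 | (3S)-6-methoxy-2-{[(3S)-6-methoxy-2-methylhex-1-en-5-yn-3-yl]oxy}-2-methylhex-5-yn-3-ol | C=C(C)[C@H](CC#COC)OC(C)(C)[C@@H](O)CC#COC
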